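The C50 skeleton is cut at the two sp2–sp2 single bonds C6–C7 and C6′–C7′, where the tetrasubstituted ring-alkene carbons C6 (ring A) and C6′ (ring B) meet the achiral, all-E, centrosymmetric C7–C7′ nonaene. A C22 nonaene carrying tin at one end and boron at the other is joined in one flask first to the ring A enol triflate (Stille) and then to the ring B enol triflate (Suzuki–Miyaura), so both ring–chain bonds form with no new alkene geometry and no new stereocentre. The ring triflates, of opposite configuration (2R, 2′S), come from 2-methylcyclohexenone by copper-catalysed asymmetric conjugate addition with mirror-image ligands; the chain comes from crocetin dialdehyde.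

Key step: step 17

Assumption: L* is the (S)-binaphthol-derived N,N-bis[(R)-1-phenylethyl]phosphoramidite and ent-L* its mirror image; the sense of induction is assigned on 4 by correlation, and whichever antipode gives the (3R) ketone is used for ring A, the other for ring B.

Remark: the descriptor at the ring stereocentre changes between some intermediates (4, 5, 6, 7 and 12, 13, 14, 15) only because the CIP priorities change; the spatial arrangement is constant within each series. The methyl-bearing C6 of the trimethylcyclohexanones is carried as both epimers (RS) and becomes sp2 in the triflates.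

**Ring A triflate**

Step 1
Reactants: 1 2-methylcyclohex-2-en-1-one; 2 but-3-enylmagnesium bromide
Product: 4 (3R)-3-(but-3-enyl)-2,2-dimethylcyclohexan-1-one, via magnesium enolate 3 (not isolated)
Conditions: Cu(O2CC4H3S) (copper thiophene-2-carboxylate, 2 mol %), L* (4 mol %), Et2O, −30 °C; then MeI, DMPU, −30 °C → rt
Reagents that add atoms: iodomethane, IC
Why: Copper-catalysed asymmetric conjugate addition of a primary alkyl Grignard reagent to an α-substituted cyclic enone should set C3 by ligand-controlled face selection, and the regiodefined magnesium enolate is then C-methylated at C2 (enolate alkylation) to create the gem-dimethyl carbon.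

Step 2
Reactants: 4 (3R)-3-(but-3-enyl)-2,2-dimethylcyclohexan-1-one
Product: 6 (3S,6RS)-3-(but-3-enyl)-2,2,6-trimethylcyclohexan-1-one, via lithium enolate 5 (not isolated)
Conditions: LiN(i-Pr)2, THF, −78 °C; MeI, −78 → 0 °C
Reagents that add atoms: iodomethane, IC
Why: Kinetic enolate alkylation can occur only at C6 because C2 is quaternary, so this installs the carbon that becomes the vinylic methyl of the triflate; C3 is not enolisable and is untouched.

Step 3
Reactants: 6 (3S,6RS)-3-(but-3-enyl)-2,2,6-trimethylcyclohexan-1-one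
Product: 7 (3R,6RS)-3-[(2E)-but-2-enyl]-2,2,6-trimethylcyclohexan-1-one
Conditions: Pd(dba)2 (1 mol %), P(t-Bu)3 (1 mol %), i-PrCOCl (1 mol %), toluene, 80 °C, stopped when the terminal alkene is consumed
Reagents that add atoms: none
Why: Palladium hydride-catalysed alkene isomerisation (hydropalladation then β-hydride elimination) is kinetically selective for a one-position shift of a terminal alkene to the (E)-2-alkene, which turns the homoallyl chain into an allyl-type chain without touching the ketone or C3.

Step 4
Reactants: 7 (3R,6RS)-3-[(2E)-but-2-enyl]-2,2,6-trimethylcyclohexan-1-one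
Product: 8 (3R,6RS)-2,2,6-trimethyl-3-(3-methylbut-2-enyl)cyclohexan-1-one
Conditions: second-generation Grubbs catalyst (5 mol %), 2-methylbut-2-ene/CH2Cl2, 40 °C
Reagents that add atoms: 2-methylbut-2-ene, CC=C(C)C
Why: Olefin cross-metathesis with excess 2-methylbut-2-ene exchanges the ethylidene terminus for isopropylidene, the standard conversion of an allyl or crotyl group into prenyl, driven by loss of volatile but-2-ene.

Step 5
Reactants: 8 (3R,6RS)-2,2,6-trimethyl-3-(3-methylbut-2-enyl)cyclohexan-1-one
Product: 10 (5R)-2,6,6-trimethyl-5-(3-methylbut-2-enyl)cyclohex-1-en-1-yl trifluoromethanesulfonate (ring A triflate), via potassium enolate 9 (not isolated)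
Conditions: KN(SiMe3)2, THF, −78 °C; PhNTf2, −78 °C → rt
Reagents that add atoms: N-phenylbis(trifluoromethanesulfonimide), O=S(=O)(N(c1ccccc1)S(=O)(=O)C(F)(F)F)C(F)(F)F
Why: Enolate O-sulfonylation works on the only enolate the ketone can form (toward the methyl-bearing carbon), as for 2,2,6-trimethylcyclohexanone, so both C6 epimers converge on one tetrasubstituted enol triflate with the ring stereocentre retained.

**Ring B triflate**

Step 6
Reactants: 1 2-methylcyclohex-2-en-1-one; 2 but-3-enylmagnesium bromide
Product: 12 (3S)-3-(but-3-enyl)-2,2-dimethylcyclohexan-1-one, via magnesium enolate 11 (not isolated)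
Conditions: Cu(O2CC4H3S) (2 mol %), ent-L* (4 mol %), Et2O, −30 °C; then MeI, DMPU, −30 °C → rt
Reagents that add atoms: iodomethane, IC
Why: The same copper-catalysed asymmetric conjugate addition and enolate methylation as in step 1, run with the mirror-image ligand, should deliver the antipodal C3 centre required for ring B.

Step 7
Reactants: 12 (3S)-3-(but-3-enyl)-2,2-dimethylcyclohexan-1-one
Product: 14 (3R,6RS)-3-(but-3-enyl)-2,2,6-trimethylcyclohexan-1-one, via lithium enolate 13 (not isolated)
Conditions: LiN(i-Pr)2, THF, −78 °C; MeI, −78 → 0 °C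
Reagents that add atoms: iodomethane, IC
Why: Kinetic enolate alkylation at the only enolisable position (C6), as in step 2.

Step 8
Reactants: 14 (3R,6RS)-3-(but-3-enyl)-2,2,6-trimethylcyclohexan-1-one
Product: 15 (3S,6RS)-3-[(2E)-but-2-enyl]-2,2,6-trimethylcyclohexan-1-one
Conditions: Pd(dba)2 (1 mol %), P(t-Bu)3 (1 mol %), i-PrCOCl (1 mol %), toluene, 80 °C
Reagents that add atoms: none
Why: Palladium hydride-catalysed one-position alkene isomerisation, as in step 3, places the double bond where oxidative cleavage leaves a two-carbon chain.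

Step 9
Reactants: 15 (3S,6RS)-3-[(2E)-but-2-enyl]-2,2,6-trimethylcyclohexan-1-one
Product: 17 (3S,6RS)-3-(2-hydroxyethyl)-2,2,6-trimethylcyclohexan-1-one, via keto aldehyde 16 (not isolated)
Conditions: O3, CH2Cl2/MeOH, −78 °C; Me2S, −78 → 0 °C; then NaBH4, −40 °C
Reagents that add atoms: ozone, [O-][O+]=O
Why: Ozonolysis with reductive work-up cleaves the side-chain alkene to the aldehyde, and borohydride at low temperature should reduce it chemoselectively because the ring ketone is flanked by a quaternary and a tertiary carbon.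

Step 10
Reactants: 17 (3S,6RS)-3-(2-hydroxyethyl)-2,2,6-trimethylcyclohexan-1-one
Product: 18 (3S,6RS)-3-(2-iodoethyl)-2,2,6-trimethylcyclohexan-1-one
Conditions: [I][I] (iodine), PPh3, imidazole, CH2Cl2, 0 °C → rt
Reagents that add atoms: iodine, [I][I]
Why: Appel-type iodination converts the primary alcohol to the iodide by SN2 displacement of the oxyphosphonium intermediate.

Step 11
Reactants: 18 (3S,6RS)-3-(2-iodoethyl)-2,2,6-trimethylcyclohexan-1-one
Product: 19 triphenyl{2-[(1S,4RS)-2,2,4-trimethyl-3-oxocyclohexyl]ethyl}phosphonium iodide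
Conditions: PPh3, MeCN, reflux
Reagents that add atoms: triphenylphosphine, c1ccc(cc1)P(c1ccccc1)c1ccccc1
Why: SN2 quaternisation of triphenylphosphine by an unhindered primary iodide gives the Wittig salt, which should be crystalline and so offers a point for enantiomeric enrichment by recrystallisation.

Step 12
Reactants: 19 triphenyl{2-[(1S,4RS)-2,2,4-trimethyl-3-oxocyclohexyl]ethyl}phosphonium iodide; 20 1,3-bis(tert-butyldimethylsilyloxy)propan-2-one
Product: 22 (3S,6RS)-3-[4-(tert-butyldimethylsilyloxy)-3-(tert-butyldimethylsilyloxymethyl)but-2-enyl]-2,2,6-trimethylcyclohexan-1-one, via phosphorus ylide 21 (not isolated)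
Conditions: NaN(SiMe3)2, THF, −78 → 0 °C; then 20, −78 °C → rt
Reagents that add atoms: none
Why: Wittig olefination of a symmetrical ketone by a non-stabilised ylide gives the trisubstituted alkene with no geometry to control (the two silyloxymethyl arms are identical), while the hindered ring ketone is less acidic than the phosphonium CH2 and too crowded to be olefinated.

Step 13
Reactants: 22 (3S,6RS)-3-[4-(tert-butyldimethylsilyloxy)-3-(tert-butyldimethylsilyloxymethyl)but-2-enyl]-2,2,6-trimethylcyclohexan-1-one
Product: 24 (5S)-5-[4-(tert-butyldimethylsilyloxy)-3-(tert-butyldimethylsilyloxymethyl)but-2-enyl]-2,6,6-trimethylcyclohex-1-en-1-yl trifluoromethanesulfonate (ring B triflate), via potassium enolate 23 (not isolated)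
Conditions: KN(SiMe3)2, THF, −78 °C; PhNTf2, −78 °C → rt
Reagents that add atoms: N-phenylbis(trifluoromethanesulfonimide), O=S(=O)(N(c1ccccc1)S(=O)(=O)C(F)(F)F)C(F)(F)F
Why: Enolate O-sulfonylation of the single possible enolate, as in step 5; the silyl ethers and the side-chain alkene are inert to the amide base.

**C22 linchpin**

Step 14
Reactants: 25 dibromomethane; 26 tributyltin chloride
Product: 28 tributyl(dibromomethyl)stannane, via dibromomethyllithium 27 (not isolated)
Conditions: LiN(i-Pr)2, THF, −78 °C; then 26, −78 °C → rt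
Reagents that add atoms: none
Why: Deprotonation of dibromomethane gives the lithium carbenoid, which is trapped at low temperature by nucleophilic substitution at tin.

Step 15
Reactants: 29 crocetin dialdehyde; 30 2-(dichloromethyl)-4,4,5,5-tetramethyl-1,3,2-dioxaborolane
Product: 31 (2E,4E,6E,8E,10E,12E,14E,16E)-2,6,11,15-tetramethyl-17-(4,4,5,5-tetramethyl-1,3,2-dioxaborolan-2-yl)heptadeca-2,4,6,8,10,12,14,16-octaenal
Conditions: 29 (2.5 equiv), 30 (1 equiv), CrCl2 (6 equiv), LiI (4 equiv), THF, rt, dark; excess 29 recovered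
Reagents that add atoms: none
Why: Takai–Utimoto-type boryl-olefination with divalent chromium adds a geminal dichromium species (from the diiodide formed in the flask) to the aldehyde and eliminates to the E-alkenylboronate, and keeping the boron reagent limiting against excess dialdehyde should favour mono-olefination.

Step 16
Reactants: 31 the boronate aldehyde of step 15; 28 tributyl(dibromomethyl)stannane
Product: 32 all-E 18-(tributylstannyl)-3,7,12,16-tetramethyloctadeca-1,3,5,7,9,11,13,15,17-nonaenylboronic acid pinacol ester (C22 linchpin)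
Conditions: CrCl2 (10 equiv), LiI (4 equiv), THF/DMF, rt, dark; chromatography on Et3N-deactivated silica
Reagents that add atoms: none
Why: Takai-type stannyl-olefination with divalent chromium converts the remaining aldehyde into the E-alkenylstannane under neutral conditions that leave the pinacol boronate and the heptaene untouched.

**Union and release**

Step 17
Reactants: 32 C22 linchpin; 10 ring A triflate; 24 ring B triflate
Product: 34 bis(tert-butyldimethylsilyl) ether of the target, via ring A nonaenylboronate 33 (not isolated)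
Conditions: 32, 10, Pd2(dba)3 (5 mol %), AsPh3 (40 mol %), NMP, 55 °C, dark; then 24, aq K3PO4, THF, 50 °C
Reagents that add atoms: none
Why: Zerovalent palladium inserts into the C6–O bond of triflate 10, and under base-free conditions only the alkenylstannane end of 32 transmetalates, so reductive elimination forms C6–C7 and leaves the boronate as 33. Aqueous phosphate then converts the pinacol boronate into a borate that transmetalates to the alkenylpalladium formed from 24, giving C6′–C7′. The closest known chemistry is the one-pot Stille then Suzuki–Miyaura coupling of dienes and polyenes metalated with tin and boron at opposite ends, and the cross-coupling of 2,6,6-trimethylcyclohexenyl triflates in retinoid synthesis. No ring is closed and no stereocentre is formed; C2 and C2′ are remote sp3 centres and are not touched. The step needs chemoselectivity between tin and boron, which the absence and then presence of base provides, and assignment of each ring to its end, which is secured because 10 is consumed before 24 is added. It also needs retention of the all-E geometry, which follows from stereoretentive transmetalation and reductive elimination at moderate temperature in the dark.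

Step 18
Reactants: 34 bis(tert-butyldimethylsilyl) ether of the target
Product: 35 (2R,2′S)-2-(3-methylbut-2-enyl)-2′-[4-hydroxy-3-(hydroxymethyl)but-2-enyl]-β,β-carotene (target)
Conditions: Bu4NF, THF, 0 °C → rt, dark; then EtOH, 60 °C, dark, crystallisation
Reagents that add atoms: none
Why: Fluoride-mediated desilylation frees the two primary allylic alcohols without affecting the polyene, and gentle warming in the dark followed by crystallisation should return any Z isomers to the thermodynamically preferred all-E form.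

**Compound list**

1 | 2-methylcyclohex-2-en-1-one | CC1=CCCCC1=O | starting material
2 | but-3-enylmagnesium bromide | C=CCC[Mg]Br | starting material
3 | bromomagnesium (3R)-3-(but-3-enyl)-2-methylcyclohex-1-en-1-olate | C=CCC[C@H]1CCCC(O[Mg]Br)=C1C | intermediate
4 | (3R)-3-(but-3-enyl)-2,2-dimethylcyclohexan-1-one | C=CCC[C@H]1CCCC(=O)C1(C)C | intermediate
5 | lithium (5S)-5-(but-3-enyl)-6,6-dimethylcyclohex-1-en-1-olate | C=CCC[C@H]1CCC=C(O[Li])C1(C)C | intermediate
6 | (3S,6RS)-3-(but-3-enyl)-2,2,6-trimethylcyclohexan-1-one | C=CCC[C@H]1CCC(C)C(=O)C1(C)C | intermediate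
7 | (3R,6RS)-3-[(2E)-but-2-enyl]-2,2,6-trimethylcyclohexan-1-one | C/C=C/C[C@H]1CCC(C)C(=O)C1(C)C | intermediate
8 | (3R,6RS)-2,2,6-trimethyl-3-(3-methylbut-2-enyl)cyclohexan-1-one | CC(C)=CC[C@H]1CCC(C)C(=O)C1(C)C | intermediate
9 | potassium (5R)-2,6,6-trimethyl-5-(3-methylbut-2-enyl)cyclohex-1-en-1-olate | CC(C)=CC[C@H]1CCC(C)=C(O[K])C1(C)C | intermediate
10 | (5R)-2,6,6-trimethyl-5-(3-methylbut-2-enyl)cyclohex-1-en-1-yl trifluoromethanesulfonate (ring A triflate) | CC(C)=CC[C@H]1CCC(C)=C(OS(=O)(=O)C(F)(F)F)C1(C)C | intermediate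
11 | bromomagnesium (3S)-3-(but-3-enyl)-2-methylcyclohex-1-en-1-olate | C=CCC[C@@H]1CCCC(O[Mg]Br)=C1C | intermediate
12 | (3S)-3-(but-3-enyl)-2,2-dimethylcyclohexan-1-one | C=CCC[C@@H]1CCCC(=O)C1(C)C | intermediate
13 | lithium (5R)-5-(but-3-enyl)-6,6-dimethylcyclohex-1-en-1-olate | C=CCC[C@@H]1CCC=C(O[Li])C1(C)C | intermediate
14 | (3R,6RS)-3-(but-3-enyl)-2,2,6-trimethylcyclohexan-1-one | C=CCC[C@@H]1CCC(C)C(=O)C1(C)C | intermediate
15 | (3S,6RS)-3-[(2E)-but-2-enyl]-2,2,6-trimethylcyclohexan-1-one | C/C=C/C[C@@H]1CCC(C)C(=O)C1(C)C | intermediate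
16 | 2-[(1S,4RS)-2,2,4-trimethyl-3-oxocyclohexyl]acetaldehyde | O=CC[C@@H]1CCC(C)C(=O)C1(C)C | intermediate
17 | (3S,6RS)-3-(2-hydroxyethyl)-2,2,6-trimethylcyclohexan-1-one | OCC[C@@H]1CCC(C)C(=O)C1(C)C | intermediate
18 | (3S,6RS)-3-(2-iodoethyl)-2,2,6-trimethylcyclohexan-1-one | ICC[C@@H]1CCC(C)C(=O)C1(C)C | intermediate
19 | triphenyl{2-[(1S,4RS)-2,2,4-trimethyl-3-oxocyclohexyl]ethyl}phosphonium iodide | [I-].c1ccccc1[P+](c1ccccc1)(c1ccccc1)CC[C@@H]1CCC(C)C(=O)C1(C)C | intermediate
20 | 1,3-bis(tert-butyldimethylsilyloxy)propan-2-one | CC(C)(C)[Si](C)(C)OCC(=O)CO[Si](C)(C)C(C)(C)C | starting material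
21 | (3S,6RS)-2,2,6-trimethyl-3-[2-(triphenyl-λ5-phosphanylidene)ethyl]cyclohexan-1-one | c1ccccc1P(c1ccccc1)(c1ccccc1)=CC[C@@H]1CCC(C)C(=O)C1(C)C | intermediate
22 | (3S,6RS)-3-[4-(tert-butyldimethylsilyloxy)-3-(tert-butyldimethylsilyloxymethyl)but-2-enyl]-2,2,6-trimethylcyclohexan-1-one | CC(C)(C)[Si](C)(C)OCC(CO[Si](C)(C)C(C)(C)C)=CC[C@@H]1CCC(C)C(=O)C1(C)C | intermediate
23 | potassium (5S)-5-[4-(tert-butyldimethylsilyloxy)-3-(tert-butyldimethylsilyloxymethyl)but-2-enyl]-2,6,6-trimethylcyclohex-1-en-1-olate | CC(C)(C)[Si](C)(C)OCC(CO[Si](C)(C)C(C)(C)C)=CC[C@@H]1CCC(C)=C(O[K])C1(C)C | intermediate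
24 | (5S)-5-[4-(tert-butyldimethylsilyloxy)-3-(tert-butyldimethylsilyloxymethyl)but-2-enyl]-2,6,6-trimethylcyclohex-1-en-1-yl trifluoromethanesulfonate (ring B triflate) | CC(C)(C)[Si](C)(C)OCC(CO[Si](C)(C)C(C)(C)C)=CC[C@@H]1CCC(C)=C(OS(=O)(=O)C(F)(F)F)C1(C)C | intermediate
25 | dibromomethane | BrCBr | starting material
26 | tributyltin chloride | CCCC[Sn](Cl)(CCCC)CCCC | starting material
27 | dibromomethyllithium | [Li]C(Br)Br | intermediate
28 | tributyl(dibromomethyl)stannane | CCCC[Sn](CCCC)(CCCC)C(Br)Br | intermediate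
29 | crocetin dialdehyde, (all-E)-2,6,11,15-tetramethylhexadeca-2,4,6,8,10,12,14-heptaenedial | O=C/C(C)=C/C=C/C(C)=C/C=C/C=C(C)/C=C/C=C(C)/C=O | starting material
30 | 2-(dichloromethyl)-4,4,5,5-tetramethyl-1,3,2-dioxaborolane | ClC(Cl)B1OC(C)(C)C(C)(C)O1 | starting material
31 | (2E,4E,6E,8E,10E,12E,14E,16E)-2,6,11,15-tetramethyl-17-(4,4,5,5-tetramethyl-1,3,2-dioxaborolan-2-yl)heptadeca-2,4,6,8,10,12,14,16-octaenal | O=C/C(C)=C/C=C/C(C)=C/C=C/C=C(C)/C=C/C=C(C)/C=C/B1OC(C)(C)C(C)(C)O1 | intermediate
32 | all-E 18-(tributylstannyl)-3,7,12,16-tetramethyloctadeca-1,3,5,7,9,11,13,15,17-nonaenylboronic acid pinacol ester (C22 linchpin) | CCCC[Sn](CCCC)(CCCC)/C=C/C(C)=C/C=C/C(C)=C/C=C/C=C(C)/C=C/C=C(C)/C=C/B1OC(C)(C)C(C)(C)O1 | intermediate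
33 | all-E 3,7,12,16-tetramethyl-18-[(5R)-2,6,6-trimethyl-5-(3-methylbut-2-enyl)cyclohex-1-enyl]octadeca-1,3,5,7,9,11,13,15,17-nonaenylboronic acid pinacol ester (ring A nonaenylboronate) | CC(C)=CC[C@H]1CCC(C)=C(/C=C/C(C)=C/C=C/C(C)=C/C=C/C=C(C)/C=C/C=C(C)/C=C/B2OC(C)(C)C(C)(C)O2)C1(C)C | intermediate
34 | (2R,2′S)-2-(3-methylbut-2-enyl)-2′-[4-(tert-butyldimethylsilyloxy)-3-(tert-butyldimethylsilyloxymethyl)but-2-enyl]-β,β-carotene, all-E (bis-silyl ether of the target) | CC(C)=CC[C@H]1CCC(C)=C(/C=C/C(C)=C/C=C/C(C)=C/C=C/C=C(C)/C=C/C=C(C)/C=C/C2=C(C)CC[C@@H](CC=C(CO[Si](C)(C)C(C)(C)C)CO[Si](C)(C)C(C)(C)C)C2(C)C)C1(C)C | intermediate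
35 | (2R,2′S)-2-(3-methylbut-2-enyl)-2′-[4-hydroxy-3-(hydroxymethyl)but-2-enyl]-β,β-carotene, all-E (CNP0213288.1) | CC(C)=CC[C@H]1CCC(C)=C(/C=C/C(C)=C/C=C/C(C)=C/C=C/C=C(C)/C=C/C=C(C)/C=C/C2=C(C)CC[C@@H](CC=C(CO)CO)C2(C)C)C1(C)C | target

**Step count**

Total: 18 steps. Longest linear sequence: 10 steps (steps 6 to 13, then 17 and 18, from 1).

**Steps most likely to fail**

Step 17. Oxidative addition and transmetalation at the two hindered tetrasubstituted triflates may be slow. That gives time for loss of tin or boron from the nonaene by protonolysis, for hydrolysis of triflate 24 by the aqueous base, and for E/Z scrambling. The fallback runs the two couplings in separate flasks and changes the second electrophile. It sets out from 22 and from 33, which is now isolated after the Stille half alone (32 with 10, Pd2(dba)3, AsPh3, NMP). Ketone 22 is condensed with hydrazine (N2H4·H2O, Et3N, EtOH, reflux) to the ring B hydrazone F1. Barton iodination (iodine, tetramethylguanidine, Et2O) converts it into the ring B alkenyl iodide F2. Suzuki–Miyaura coupling of F2 with 33 (Pd(PPh3)4, TlOEt, THF, rt), a combination known for 2-iodo-1,3,3-trimethylcyclohexenes, returns to the route at 34.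

Step 16. The tributylstannyl group may be lost by protonolysis during isolation, or the doubly metalated nonaene may decompose or isomerise before it is used. The fallback puts tin on only after the first ring is attached. It sets out from 31 and 24. Suzuki–Miyaura coupling (Pd(PPh3)4, aq K3PO4, THF, 50 °C) gives the ring B polyenal F3. Chromium-mediated stannyl-olefination of F3 with 28 (CrCl2, LiI, THF/DMF) gives the ring B nonaenylstannane F4. F4 is used crude in a Stille coupling with 10 (Pd2(dba)3, AsPh3, NMP), returning to the route at 34.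

Step 1 (and its mirror image, step 6). Face selectivity in the conjugate addition may be insufficient, or proton transfer may compete with methylation of the magnesium enolate; either would carry stereoisomers into the target. Because the two rings need opposite configurations, a racemic route with separation wastes nothing. The fallback sets out from 1 and 2. CuBr·SMe2-catalysed conjugate addition in the presence of Me3SiCl (THF, −78 °C) gives the racemic silyl enol ether F5. MeLi then MeI (THF, DMPU) gives the racemic ketone F6. Preparative chromatography on a chiral stationary phase separates F6 into its antipodes, returning to the route at 4 for ring A and at 12 for ring B.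

**Further compounds**

F1 | step 17 | (3S,6RS)-3-[4-(tert-butyldimethylsilyloxy)-3-(tert-butyldimethylsilyloxymethyl)but-2-enyl]-2,2,6-trimethylcyclohexan-1-one hydrazone (ring B hydrazone) | CC(C)(C)[Si](C)(C)OCC(CO[Si](C)(C)C(C)(C)C)=CC[C@@H]1CCC(C)C(=NN)C1(C)C
F2 | step 17 | {2-[2-((1S)-3-iodo-2,2,4-trimethylcyclohex-3-en-1-yl)ethylidene]propane-1,3-diyl}bis(oxy)bis(tert-butyldimethylsilane) (ring B alkenyl iodide) | CC(C)(C)[Si](C)(C)OCC(CO[Si](C)(C)C(C)(C)C)=CC[C@@H]1CCC(C)=C(I)C1(C)C
F3 | step 16 | all-E 2,6,11,15-tetramethyl-17-{(5S)-5-[4-(tert-butyldimethylsilyloxy)-3-(tert-butyldimethylsilyloxymethyl)but-2-enyl]-2,6,6-trimethylcyclohex-1-enyl}heptadeca-2,4,6,8,10,12,14,16-octaenal (ring B polyenal) | O=C/C(C)=C/C=C/C(C)=C/C=C/C=C(C)/C=C/C=C(C)/C=C/C1=C(C)CC[C@@H](CC=C(CO[Si](C)(C)C(C)(C)C)CO[Si](C)(C)C(C)(C)C)C1(C)C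
F4 | step 16 | tributyl[all-E 3,7,12,16-tetramethyl-18-{(5S)-5-[4-(tert-butyldimethylsilyloxy)-3-(tert-butyldimethylsilyloxymethyl)but-2-enyl]-2,6,6-trimethylcyclohex-1-enyl}octadeca-1,3,5,7,9,11,13,15,17-nonaenyl]stannane (ring B nonaenylstannane) | CCCC[Sn](CCCC)(CCCC)/C=C/C(C)=C/C=C/C(C)=C/C=C/C=C(C)/C=C/C=C(C)/C=C/C1=C(C)CC[C@@H](CC=C(CO[Si](C)(C)C(C)(C)C)CO[Si](C)(C)C(C)(C)C)C1(C)C
F5 | step 1 | racemic {[3-(but-3-enyl)-2-methylcyclohex-1-en-1-yl]oxy}trimethylsilane | C=CCCC1CCCC(O[Si](C)(C)C)=C1C
F6 | step 1 | racemic 3-(but-3-enyl)-2,2-dimethylcyclohexan-1-one | C=CCCC1CCCC(=O)C1(C)C
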